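(The readings stem from a simulated flask with constants of no real substance, and the scatter is random.)

A one-step world has one product, but Monday's flask, where Q at 0.180 M is a smaller charge than J or Z, shows two, X and G, so the meeting took up how the yield divides.

in all of them: J 0.30 M

|  | Q | Z | remark | time |
|---|---|---|---|---|
| Monday's | 0.18 M | 0.36 M (fed, over 5.0 h) | the very flask that is asked about, followed so far; the fed solution adds 0.25 times the starting volume |  |
| Tuesday's | 0.18 M | 0.24 M (fed, over 5.0 h) | run made earlier; the fed solution adds 0.25 times the starting volume |  |
| flask | 0.180 M | 0.360 M (fed, over 5.0 h) | the fed solution adds 0.25 times the starting volume | 15 d |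

- Monday's (time / d: X / %, G / %): 0.250: 5.9, 0; 0.833: 24.4, 5.0; 1.25: 30.3, 9.0; 2.00: 34.7, 14.6; 3.00: 36.8, 18.4
- Tuesday's (time / d: X / %, G / %): 3.00: 31.7, 15.3; 6.00: 35.4, 19.2; 10.0: 37.8, 21.0; 12.0: 37.7, 21.6; 15.0: 38.3, 21.4

(standard deviation of a reading: 0.3 percentage points)

- every charge counts on the volume at the start, and the solution that is fed holds the whole dose
- the reaction counts as stopped when no species that holds the J changes by six tenths of a point or more over the second half of the time

- the state of affairs at 15 d: stopped, and by what, or still going (Q has run out first / Z has run out first / forward and back rates have come level / it is still moving / all of J has reacted)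
- X at 15 d, in percent of the J charged
- G at 15 d, in percent of the J charged

**Minutes.** I proposed treating X and G as a fast equilibrium and reckoning with what it leaves free, namely the pool X + G, which I took to equal the charge of the limiting reagent, each of J, Q and Z going in once. I argued that Tuesday's run supports this pool, since its X + G reads 59.7% at 15.0 d against a Q charge worth 60.0% of J. I then asked the meeting to carry one number, read as 36.0% over Tuesday's readings from 10.0 d to 15.0 d, with their scatter of 0.3 percentage points: G's share of the pool, [G]/([X]+[G]). Monday's pool stood at 55.2% at 3.00 d and had 60.0% to reach, so my reckoning for 15 d was G 21.6% and X 38.4%.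

The forecaster reasoned differently, holding that “G takes a second Z”, which my share does not need, and forecast: Q has run out first, with X 37.8% (35.5% to 39%) and G 22.2% (21% to 24.5%). The two reckonings both have Q as the limiting reagent but give different figures.

**Result.** At 15 d the flask gives: Q has run out first, with Q at 0% of its charge, X 38.2% and G 21.8%.

    X ⇌ G (K = 0.570, k = 0.0250 h⁻¹)
    Z + E → X (k = 0.210 M⁻¹ h⁻¹)
    J + Q → E (k = 0.980 M⁻¹ h⁻¹)

In these equations each X formed from E has taken up one Q and one Z, and G forms from X without further Z. The neighbouring flask is charged with 0.090 M of Z, a smaller charge than J or Q, with everything else as in the recipe. Its pool is therefore 30.0%, and the share 36.0% divides that into G 10.8% and X 19.2%. At 15.0 d that flask gives G 10.9% and X 19.1%, with Z down to 0.242% of its charge, and E still holds 30.1% of the J charged.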